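## Structural features

The target is a 2,2-dimethyl-2H-chromene: a benzene ring (ring A, C4a to C8a) fused to a pyran (ring B) that holds the ether oxygen O1, the quaternary gem-dimethyl carbon C2 and a styrene-type C3=C4 double bond. Ring A is a fully differentiated phloroglucinol, with O1 on C8a, a free hydroxyl on C5, a methoxy group on C7, the 3-oxo-3-phenylpropanoyl chain on C6 between hydroxyl and methoxy, and hydrogen only at C8. There is no stereocentre; the only stereochemical element in any route is the cis arrangement of C4a and C2 across C3=C4, which the ring then locks. The fragile groups are the 1,3-diketone next to a free phenol (acid causes cyclodehydration to a 4H-chromen-4-one, hot base causes retro-Claisen cleavage), the chromene (an allylic aryl ether and electron-rich styrene that ionises or polymerises with acid and reacts with electrophilic oxidants) and the electron-rich arene. The real difficulty is regiochemical: three oxygens on one ring must be told apart, and the acyl chain must enter C6 and not the equally activated C8. The key step exploits the fact that C4a is flanked by C5 and C8a, both of which end up bearing oxygen. With the same halogen on both carbons, closure of O1 onto either one gives the same chromene; the halogen left over marks C5 and, through its acidifying effect, also the neighbouring C6.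

## Logic of the disconnections

16 ⇒ 14 + 15. The bond between the methylene carbon and the benzoyl carbon is cut. C-acylation of a methyl ketone enolate is the classical entry to ortho-hydroxyaryl 1,3-diketones. Placing it last means the finished diketone never meets acid, a metal catalyst or a deprotection. The side chain shrinks to an acetyl group plus a commercial acid chloride. The forward step needs complete formation of the phenoxide–enolate dianion, acylation at carbon, and a cold, weakly acidic quench.

14 ⇒ 13. The C5–O bond is cut, with the hydroxyl arising from the bromine that survives the ring closure. Doing this after the acetyl group is in place removes any phenol protecting group and avoids an ortho-hydroxybenzylic alcohol on a phloroglucinol-type ring, which would ionise readily. The forward step is a C–O coupling with hydroxide at a carbon carrying two ortho substituents, in the presence of an enolisable ketone.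

13 ⇒ 10 + 11. The C6–C(acetyl) bond is cut. In 10 the hydrogen at C6 is the only ring hydrogen flanked by bromine and methoxy, so a lithium amide should remove it in preference to the hydrogen at C8. The bromine thus acts first as the regiochemical control element and later as the hydroxyl precursor. A sequence through a C5 phenol, ortho-formylation and Lewis-acid homologation of the aldehyde with a diazo ketone was weighed and set aside: electron-rich, doubly ortho-substituted aryl aldehydes favour aryl migration in that reaction, and the sequence would add a protection and an acidic deprotection. The forward step must keep the ortho-bromoaryllithium cold and use an acyl donor that stops at the ketone.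

10 ⇒ 9. The C8a–O1 bond is cut, which opens ring B. The precursor has one tertiary hydroxyl and two equivalent C–Br bonds, so no regiochemical decision arises. It is used without protecting or spectator groups, since nothing in it needs masking. The forward step must achieve C–O reductive elimination from a hindered tertiary alkoxide, a single closure, and retention of the Z alkene.

9 ⇒ 6 + 7. The two C–CH3 bonds at the future C2 are cut. This reduces the tertiary allylic alcohol to a Z enoate and two equivalents of a methyl nucleophile. The forward step must add twice in 1,2-fashion without conjugate addition, without touching the aryl bromides and without loss of the Z geometry.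

6 ⇒ 4 + 5. The C3=C4 double bond is cut. A Z-selective phosphonate olefination of an aryl aldehyde sets the only geometric element of the route in one step. The demand is kinetic Z-selectivity with a benzaldehyde bearing two ortho bromines.

4 ⇒ 1 + 2. The C4a–C4 bond is cut. The arene hydrogen between the two bromines of 1 is the most acidic, so deprotonation followed by formylation gives the symmetric aldehyde directly. The base must deprotonate and not exchange bromine, and the temperature must stay low enough to prevent halogen migration.

## Other disconnections considered

Alternative 1: The cut removes both bonds at the aryl ketone carbon, C6–C(=O) and C(=O)–CH2, so the chain is assembled from three pieces. In the forward step zerovalent palladium would insert into the C6–I bond of the protected iodide A2, carbon monoxide A4 would insert to give an aroylpalladium species, and the enolate of acetophenone A3 would be acylated at carbon to release the protected diketone A1.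
- In favour: it is convergent, forms two C–C bonds of the diketone in one operation and needs no aryl methyl ketone. On bonds formed per step it is better than steps 5 and 7 of the chosen plan taken together.
- Against: the C6 iodide sits between two alkoxy groups on an electron-rich ring, so enolate attack on a hindered aroylpalladium must outrun direct α-arylation and reduction. Iodination of a 5,7-dioxygenated chromene would have to choose C6 over C8, a choice the chosen plan avoids because the C5 bromine directs metalation to C6. The phenol must be carried as a methoxymethyl ether and freed with acid on the finished hydroxy diketone, which is where cyclodehydration and chromene damage are most to be feared.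
- Comparison on structure: the alternative leaves the chromene construction open and would still need something like steps 1 to 4.
- Comparison on mechanism: both plans rest on an aryl halide and palladium, and in using only catalytic metal for its strategic step the alternative is the equal of step 4.
- Comparison on step economy: from 10, hydroxyl formation, protection, iodination, carbonylation and deprotection would be five operations against three (steps 5 to 7).

Alternative 2: The cut is in ring A itself, at C4a–C8a and C5–C6, so the arene is built from 3-methoxycyclobut-2-enone A6 and the prenyl-substituted siloxyalkyne A7. In the forward step heating would open A6 to its ketene valence isomer, which would add across A7 with the ketene carbon bonding to the alkyne carbon that carries the prenyl group. A second four-electron opening, a six-electron closure and tautomerisation would give phenol A5. In A5 the free hydroxyl (future O1), the silyl ether (future C5 hydroxyl) and the methoxy group (C7) are already differentiated and the prenyl chain sits on C4a.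
- In favour: regiochemistry follows from the polarity of the partners, and three differentiated oxygens plus the C4a side chain arrive in one step. In bonds formed per step it is better than the chosen plan. It also delivers the C5 oxygen already in place, so no C–O coupling at a hindered bromide (step 6) would be needed.
- Against: neither A6 nor A7 is commercially available, and each needs its own short synthesis. Ring B would still have to be closed by oxidative cyclisation of the free phenol onto the prenyl group, the silyl ether removed, and C6 acylated afterwards, with the C6/C8 question open again. The thermal cascade runs through reactive ketenes in the presence of a trisubstituted alkene, which invites ene and dimerisation pathways.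
- Comparison on structure: the alternative spends its strategic step on a benzene ring that the chosen plan buys as 1.
- Comparison on mechanism: a pericyclic cascade relies on electronic bias for regiocontrol, whereas in step 4 symmetry removes the question. Both are free of protecting-group steps up to that point, where they are equal.
- Comparison on step economy: with partner syntheses, chromene closure, desilylation and a C6 acylation sequence it would be clearly longer than seven steps.

Alternative 3: The cut is between the aryl ketone carbon and the methylene carbon, with the diketone carried as an isoxazole. In the forward step the C6 aldoxime A9 would be oxidised to the nitrile oxide A10, which would add to phenylacetylene A11 with the usual 3,5-regiochemistry to give isoxazole A8. Reductive N–O cleavage, hydrolysis of the enaminone and removal of the methoxymethyl ether would then reveal the hydroxy diketone.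
- In favour: A10 carries two ortho substituents and should resist dimerisation, and the regiochemistry with a terminal alkyne is dependable. The isoxazole is a sturdier carrier of the diketone than anything in the chosen route, and on that point the alternative is better, though the chosen plan needs no such carrier because it forms the diketone last. The cycloaddition also has no C- versus O-acylation question, which is an advantage over step 7.
- Against: the oxidants that convert aldoximes to nitrile oxides are electrophilic halogen or hypervalent iodine species, which can also attack the electron-rich ring and the chromene alkene. N–O cleavage would have to spare C3=C4, which excludes catalytic hydrogenation. Enaminone hydrolysis and ether cleavage are both acidic and are applied to the hydroxy diketone.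
- Comparison on structure: it presupposes the chromene with a C6 aldehyde and a protected phenol.
- Comparison on mechanism: a concerted dipolar cycloaddition is as predictable as the enolate acylation of step 7.
- Comparison on step economy: hydroxylation of 10, formylation, protection, oxime formation, cycloaddition, N–O cleavage with hydrolysis and deprotection would be about seven operations from 10 against three.

Key step: step 4

Assumption: 16 is drawn as the diketo tautomer; it is expected to exist largely as the hydrogen-bonded enol, which is the same compound.

## Route

Step 1
Reactants: 1 3,5-dibromoanisole; 2 N,N-dimethylformamide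
Product: 4 2,6-dibromo-4-methoxybenzaldehyde, via 2,6-dibromo-4-methoxyphenyllithium 3 (not isolated)
Conditions: LiN(iPr)2 (1.1 equiv), THF, −78 °C; then 2, −78 → 0 °C; 1 M HCl
Reagents that add atoms: none
Why: Directed ortho-metalation: the lithium amide should remove the one hydrogen flanked by both bromines, the most acidic in 1, without bromine–lithium exchange. Aryllithium 3 is then formylated by 2 at −78 °C, where halogen migration and aryne formation are slow.

Step 2
Reactants: 4 2,6-dibromo-4-methoxybenzaldehyde; 5 methyl bis(2,2,2-trifluoroethyl)phosphonoacetate
Product: 6 methyl (Z)-3-(2,6-dibromo-4-methoxyphenyl)prop-2-enoate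
Conditions: KN(SiMe3)2 (1.05 equiv), 18-crown-6 (3 equiv), THF, −78 °C
Reagents that add atoms: none
Why: Still–Gennari olefination: with the electron-poor trifluoroethyl phosphonate and a crown-sequestered potassium ion, elimination from the kinetic adduct is faster than its reversal, which should give the Z enoate. Aryl aldehydes are good substrates, and the ortho bromines do not block addition to the formyl group.

Step 3
Reactants: 6 methyl (Z)-3-(2,6-dibromo-4-methoxyphenyl)prop-2-enoate; 7 methylmagnesium bromide
Product: 9 (Z)-4-(2,6-dibromo-4-methoxyphenyl)-2-methylbut-3-en-2-ol, via (Z)-4-(2,6-dibromo-4-methoxyphenyl)but-3-en-2-one 8 (not isolated)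
Conditions: MeMgBr (3.5 equiv), THF, −20 → 0 °C; sat. aq. NH4Cl
Reagents that add atoms: none
Why: Double Grignard 1,2-addition to the ester through ketone 8, the same transformation that opens coumarins to Z-configured 2-(3-hydroxy-3-methylbutenyl)phenols. MeMgBr does not exchange with aryl bromides, and the twisted, hindered β-aryl position disfavours conjugate addition, so the Z geometry should be kept.

Step 4
Reactants: 9 (Z)-4-(2,6-dibromo-4-methoxyphenyl)-2-methylbut-3-en-2-ol
Product: 10 5-bromo-7-methoxy-2,2-dimethyl-2H-chromene
Conditions: Pd(OAc)2 (3 mol %), 2-(di-tert-butylphosphino)-1,1'-binaphthyl (4 mol %), Cs2CO3 (1.5 equiv), toluene, 80 °C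
Reagents that add atoms: none
Why: Pd(OAc)2 is reduced in the flask, and the monoligated zerovalent palladium inserts into one of the two C–Br bonds; Cs2CO3 removes the hydroxyl proton, the alkoxide displaces bromide on divalent palladium to give a seven-membered aryl(alkoxo)palladium chelate, and C–O reductive elimination, driven by the bulky electron-rich phosphine, forms C8a–O1 and regenerates zerovalent palladium. The closest known reaction type is the Buchwald–Hartwig-type intramolecular C–O coupling of aryl bromides with tethered tertiary alcohols, which gives 2,2-dimethylchromans. Ring B closes as a six-membered ring by reductive elimination from that chelate, with the Z alkene holding oxygen and the C–Br carbon within bonding distance. No stereocentre is formed; the Z geometry set in step 2 simply becomes the endocyclic C3=C4 bond. The carbinol carbon has no hydrogen, so β-hydride elimination, and the C–Br reduction that would follow it, cannot occur. The step needs one closure only, which is secured because the two bromines are interconverted by rotation about the aryl–alkenyl bond, so insertion at either gives 10, and because the molecule has a single hydroxyl. After closure the remaining bromine at C5 has no internal nucleophile within reach, so it should survive for steps 5 and 6.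

Step 5
Reactants: 10 5-bromo-7-methoxy-2,2-dimethyl-2H-chromene; 11 N-methoxy-N-methylacetamide
Product: 13 1-(5-bromo-7-methoxy-2,2-dimethyl-2H-chromen-6-yl)ethan-1-one, via (5-bromo-7-methoxy-2,2-dimethyl-2H-chromen-6-yl)lithium 12 (not isolated)
Conditions: LiN(iPr)2 (1.2 equiv), THF, −78 °C; then 11 (1.5 equiv), −78 → 0 °C; sat. aq. NH4Cl
Reagents that add atoms: none
Why: Directed ortho-metalation at C6, the only ring hydrogen flanked by bromine and methoxy (as at C2 of 3-bromoanisole), with a base that leaves the C–Br bond intact; the hydrogen at C8, between two ether oxygens, is not acidic enough for a lithium amide. Weinreb ketone synthesis then stops at the ketone because the chelated tetrahedral adduct persists until work-up.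

Step 6
Reactants: 13 1-(5-bromo-7-methoxy-2,2-dimethyl-2H-chromen-6-yl)ethan-1-one
Product: 14 1-(5-hydroxy-7-methoxy-2,2-dimethyl-2H-chromen-6-yl)ethan-1-one
Conditions: Pd2(dba)3 (2 mol %), 2-di-tert-butylphosphino-2',4',6'-triisopropylbiphenyl (8 mol %), KOH (3 equiv), 1,4-dioxane/H2O, 100 °C; then 1 M HCl to pH 5
Reagents that add atoms: potassium hydroxide, [K+].[OH-]
Why: Palladium-catalysed hydroxylation of an aryl bromide with hydroxide: oxidative addition at C5–Br is helped by the ortho acetyl group, bromide is exchanged for hydroxide, and the bulky biaryl phosphine, which accepts bromides with two ortho substituents, promotes C–O reductive elimination. The product leaves as a hindered phenoxide that is a poor partner for further arylation, and the chromene, the methyl ether and the hindered aryl methyl ketone should tolerate aqueous base.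

Step 7
Reactants: 14 1-(5-hydroxy-7-methoxy-2,2-dimethyl-2H-chromen-6-yl)ethan-1-one; 15 benzoyl chloride
Product: 16 1-(5-hydroxy-7-methoxy-2,2-dimethyl-2H-chromen-6-yl)-3-phenylpropane-1,3-dione
Conditions: LiN(SiMe3)2 (4 equiv), THF, −78 → −10 °C; then 15 (1.05 equiv), −78 °C → rt; cold 0.5 M HCl to pH 4–5
Reagents that add atoms: none
Why: Crossed Claisen acylation, the one-flask form of the Baker–Venkataraman route: excess lithium amide forms the phenoxide–enolate dianion, whose carbon terminus is benzoylated by 15. The product is held as its dilithium salt, which prevents a second acylation, and any O-benzoate would be transferred to carbon under the same conditions. The cold, weakly acidic quench should release 16 without cyclodehydration of the hydroxy diketone or harm to the chromene.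

## Compound list

1 | 3,5-dibromoanisole | COc1cc(Br)cc(Br)c1 | starting material
2 | N,N-dimethylformamide | CN(C)C=O | starting material
3 | 2,6-dibromo-4-methoxyphenyllithium | [Li]c1c(Br)cc(OC)cc1Br | intermediate
4 | 2,6-dibromo-4-methoxybenzaldehyde | COc1cc(Br)c(C=O)c(Br)c1 | intermediate
5 | methyl bis(2,2,2-trifluoroethyl)phosphonoacetate | COC(=O)CP(=O)(OCC(F)(F)F)OCC(F)(F)F | starting material
6 | methyl (Z)-3-(2,6-dibromo-4-methoxyphenyl)prop-2-enoate | COC(=O)/C=C\c1c(Br)cc(OC)cc1Br | intermediate
7 | methylmagnesium bromide | C[Mg]Br | starting material
8 | (Z)-4-(2,6-dibromo-4-methoxyphenyl)but-3-en-2-one | CC(=O)/C=C\c1c(Br)cc(OC)cc1Br | intermediate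
9 | (Z)-4-(2,6-dibromo-4-methoxyphenyl)-2-methylbut-3-en-2-ol | COc1cc(Br)c(/C=C\C(C)(C)O)c(Br)c1 | intermediate
10 | 5-bromo-7-methoxy-2,2-dimethyl-2H-chromene | COc1cc(Br)c2C=CC(C)(C)Oc2c1 | intermediate
11 | N-methoxy-N-methylacetamide | CC(=O)N(C)OC | starting material
12 | (5-bromo-7-methoxy-2,2-dimethyl-2H-chromen-6-yl)lithium | [Li]c1c(OC)cc2OC(C)(C)C=Cc2c1Br | intermediate
13 | 1-(5-bromo-7-methoxy-2,2-dimethyl-2H-chromen-6-yl)ethan-1-one | COc1cc2OC(C)(C)C=Cc2c(Br)c1C(C)=O | intermediate
14 | 1-(5-hydroxy-7-methoxy-2,2-dimethyl-2H-chromen-6-yl)ethan-1-one | COc1cc2OC(C)(C)C=Cc2c(O)c1C(C)=O | intermediate
15 | benzoyl chloride | O=C(Cl)c1ccccc1 | starting material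
16 | 1-(5-hydroxy-7-methoxy-2,2-dimethyl-2H-chromen-6-yl)-3-phenylpropane-1,3-dione | COc1cc2c(c(O)c1C(=O)CC(=O)c1ccccc1)C=CC(C)(C)O2 | target

## Step count and least certain steps

Total step count: 7. Longest linear sequence: 7 steps, from 1 to 16; compounds 2, 5, 7, 11 and 15 are commercial reagents brought in along that line. No protecting group is used.

Step 4 (key step). C–O reductive elimination from a hindered tertiary alkoxide is the slow event of the cycle. While the aryl(alkoxo)palladium species waits, β-carbon elimination from the alkoxide (loss of acetone), reduction of the C–Br bond or intermolecular etherification can take over, and prolonged heating could erode the Z geometry by ionisation of the tertiary allylic alcohol. A copper catalyst (CuI, 1,10-phenanthroline, Cs2CO3) would be the first variation within the same approach. The fallback changes the bond that closes ring B. It sets out from 9: n-BuLi (2 equiv; alkoxide formation, then one bromine–lithium exchange, for which the symmetry argument holds equally), B(OMe)3 and H2O2/NaOH in one flask should give 3-bromo-2-[(Z)-3-hydroxy-3-methylbut-1-en-1-yl]-5-methoxyphenol F1. A trace of pyridinium p-toluenesulfonate in CH2Cl2 would then ionise the tertiary allylic alcohol, and capture of the cation by the phenol oxygen closes O1–C2 and returns to the route at 10.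

Step 6. The bromide has two ortho substituents and the medium is hot aqueous hydroxide. The likely failures are arrest of the catalyst through chelation of palladium by the ortho-acyl phenoxide product, slow reductive elimination, arylation of the product phenoxide by unreacted 13, or base-induced condensation of the methyl ketone. The fallback makes the C–O bond by 1,2-migration from boron instead of by reductive elimination. It sets out from 13: Miyaura borylation (bis(pinacolato)diboron, PdCl2(dppf), KOAc, dioxane, 90 °C) should give 1-[7-methoxy-2,2-dimethyl-5-(4,4,5,5-tetramethyl-1,3,2-dioxaborolan-2-yl)-2H-chromen-6-yl]ethan-1-one F2. Oxidation of its C–B bond with NaBO3·4H2O in THF/H2O at room temperature comes back to the route at 14.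

Step 5. Aryllithium 12 carries an ortho bromine and is hindered. The risks are loss of LiBr to an aryne or migration of bromine if the temperature rises before trapping, and proton transfer from the acetyl group of 11 to the aryllithium, which would return 10. The fallback exchanges the order of oxygenation and acylation and sets out from 10.
- n-BuLi, then B(OMe)3, then H2O2/NaOH should give 7-methoxy-2,2-dimethyl-2H-chromen-5-ol F3.
- Ortho-formylation with MgCl2, Et3N and paraformaldehyde in acetonitrile can only occur at C6, the one free position ortho to the hydroxyl, and should give 5-hydroxy-7-methoxy-2,2-dimethyl-2H-chromene-6-carbaldehyde F4.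
- MeMgBr (3 equiv) should give racemic 6-(1-hydroxyethyl)-7-methoxy-2,2-dimethyl-2H-chromen-5-ol F5, which would be used crude because benzylic alcohols of this type ionise easily.
- MnO2 in CH2Cl2 would oxidise the benzylic alcohol and return to the route at 14, bypassing 13 and step 6 as well.

Step 3. Ketone 8 is a Z enone, and reversible conjugate addition of halide or alkoxide to it would allow rotation and loss of the Z geometry before the second methyl addition; conjugate addition of the methyl group is the other possible leak. The fallback sets the geometry by syn addition of hydrogen to an alkyne and sets out from 4.
- Ohira–Bestmann homologation (dimethyl (1-diazo-2-oxopropyl)phosphonate, K2CO3, MeOH) should give 1,3-dibromo-2-ethynyl-5-methoxybenzene F6.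
- Deprotonation with LiN(SiMe3)2 in THF at −78 °C (an amide base, to spare the bromines) and addition to acetone should give 4-(2,6-dibromo-4-methoxyphenyl)-2-methylbut-3-yn-2-ol F7.
- Semihydrogenation (H2, Pd/CaCO3 poisoned with Pb(OAc)2, quinoline, ethyl acetate) comes back to the route at 9.

## Further compounds

F1 | step 4 | 3-bromo-2-[(Z)-3-hydroxy-3-methylbut-1-en-1-yl]-5-methoxyphenol | COc1cc(O)c(/C=C\C(C)(C)O)c(Br)c1
F2 | step 6 | 1-[7-methoxy-2,2-dimethyl-5-(4,4,5,5-tetramethyl-1,3,2-dioxaborolan-2-yl)-2H-chromen-6-yl]ethan-1-one | COc1cc2OC(C)(C)C=Cc2c(B3OC(C)(C)C(C)(C)O3)c1C(C)=O
F3 | step 5 | 7-methoxy-2,2-dimethyl-2H-chromen-5-ol | COc1cc(O)c2C=CC(C)(C)Oc2c1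
F4 | step 5 | 5-hydroxy-7-methoxy-2,2-dimethyl-2H-chromene-6-carbaldehyde | COc1cc2OC(C)(C)C=Cc2c(O)c1C=O
F5 | step 5 | 6-(1-hydroxyethyl)-7-methoxy-2,2-dimethyl-2H-chromen-5-ol (racemic) | COc1cc2OC(C)(C)C=Cc2c(O)c1C(C)O
F6 | step 3 | 1,3-dibromo-2-ethynyl-5-methoxybenzene | COc1cc(Br)c(C#C)c(Br)c1
F7 | step 3 | 4-(2,6-dibromo-4-methoxyphenyl)-2-methylbut-3-yn-2-ol | COc1cc(Br)c(C#CC(C)(C)O)c(Br)c1
A1 | alternative 1 | 1-[7-methoxy-5-(methoxymethoxy)-2,2-dimethyl-2H-chromen-6-yl]-3-phenylpropane-1,3-dione | COCOc1c(C(=O)CC(=O)c3ccccc3)c(OC)cc2c1C=CC(C)(C)O2
A2 | alternative 1 | 6-iodo-7-methoxy-5-(methoxymethoxy)-2,2-dimethyl-2H-chromene | COCOc1c(I)c(OC)cc2c1C=CC(C)(C)O2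
A3 | alternative 1 | acetophenone | CC(=O)c1ccccc1
A4 | alternative 1 | carbon monoxide | [C-]#[O+]
A5 | alternative 2 | 5-methoxy-2-(3-methylbut-2-en-1-yl)-3-[(triisopropylsilyl)oxy]phenol | COc1cc(O)c(CC=C(C)C)c(O[Si](C(C)C)(C(C)C)C(C)C)c1
A6 | alternative 2 | 3-methoxycyclobut-2-en-1-one | COC1=CC(=O)C1
A7 | alternative 2 | triisopropyl[(5-methylhex-4-en-1-yn-1-yl)oxy]silane | CC(C)=CCC#CO[Si](C(C)C)(C(C)C)C(C)C
A8 | alternative 3 | 3-[7-methoxy-5-(methoxymethoxy)-2,2-dimethyl-2H-chromen-6-yl]-5-phenylisoxazole | COCOc1c(-c3cc(-c4ccccc4)on3)c(OC)cc2c1C=CC(C)(C)O2
A9 | alternative 3 | (E)-7-methoxy-5-(methoxymethoxy)-2,2-dimethyl-2H-chromene-6-carbaldehyde oxime | COCOc1c(/C=N/O)c(OC)cc2c1C=CC(C)(C)O2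
A10 | alternative 3 | 7-methoxy-5-(methoxymethoxy)-2,2-dimethyl-2H-chromene-6-carbonitrile oxide | COCOc1c(C#[N+][O-])c(OC)cc2c1C=CC(C)(C)O2
A11 | alternative 3 | phenylacetylene | C#Cc1ccccc1
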